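The numbers were chosen freely; what happens was integrated by code.

One equivalent of incoming ligand pays for one exchange on one complex, so I kept the balance of that ligand, the limiting reagent of the exchanges, with 3.00 equiv charged against 4 sites on each complex.

starting complex 0.25 M; incoming ligand 3.00 equiv; leaving ligand 5.00 equiv; scavenger 1.20 equiv; time 5.0 min

    starting complex + complex with one exchanged → side product (k1 = 0.055 L mol⁻¹ s⁻¹)
    scavenger + leaving ligand → scavenged by-product (k2 = 1.4 L mol⁻¹ s⁻¹)
    complex with two exchanged + incoming ligand → leaving ligand + complex with three exchanged (k3 = 0.67 L mol⁻¹ s⁻¹)
    complex with one exchanged + incoming ligand → leaving ligand + complex with two exchanged (k4 = 0.93 L mol⁻¹ s⁻¹)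
    leaving ligand + incoming ligand ⇌ idle adduct, settled at all times (K5 = 0.10 L mol⁻¹)
    complex with three exchanged + incoming ligand → leaving ligand + complex with four exchanged (k6 = 0.61 L mol⁻¹ s⁻¹)
    starting complex + incoming ligand → leaving ligand + complex with one exchanged (k7 = 0.89 L mol⁻¹ s⁻¹)

* part of the starting complex that has reacted at 5.0 min
* share of the unused incoming ligand that is free and not bound as idle adduct, at 5.0 min

- in percentages every species weighs as the starting complex in it: one side product counts as two
- for leaving ligand the idle adduct is counted in
- run time (flask): 5.0 min

Each exchange uses ligand at its constant times free ligand times that complex, and the fastest constant is 0.93 L mol⁻¹ s⁻¹, so summed over the complexes the ligand goes no faster than that constant times 0.25 M times free ligand. The starting complex meanwhile decays exponentially in the time integral of free ligand with 0.89 L mol⁻¹ s⁻¹, and the side step can only lower it further. Dividing one by the other gave my rule: the fraction of starting complex left is no more than the exponential of minus the equivalents consumed times the ratio of the first-exchange constant to the fastest constant, and I called this the leftover ceiling, 5.66%. With the slowest exchange constant, 0.61 L mol⁻¹ s⁻¹, and 0.0625 M of complex, the amount I took as still open to exchange, the lifetime of the incoming ligand comes to 26.2 s, shorter than 5.0 min, so I took the incoming ligand as consumed by then and committed to at least 94.3% reacted.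

The neighbouring flask looks nearly the same but holds a quarter of the incoming ligand, 0.750 equiv, and its ceiling is 48.8%. With 0.188 M of incoming ligand against 0.25 M of starting complex, that neighbour flask cannot pay one exchange per complex charged, so I expected starting complex to stand beside complex with one exchanged, open to the side step, which needs no incoming ligand.

The same balance gave the leaving ligand: charge plus 0.750 M released, less 0.300 M taken by the scavenger, is 1.70 M, so I reckoned a free share of 85.5%.

The forecast gave 100% and 85.5%, holding that “essentially all the starting complex is gone”, a figure above my floor.

The flask gave 98.6% reacted and 85.5% free. At 0.500 min it had already used 97.9% of its starting complex, with 2.54% of the charged incoming ligand still free. The 1.4% left at the asked time lies under the ceiling of 5.66%. In the neighbour flask the ceiling of 48.8% also stood above the 21.8% of starting complex found, 78.2% had reacted, and side product held the most of the complex there, 50.2%.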